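**Plan**

1. Numbering: ring carbons C1 (stereocentre) to C14, C15 is the ester carbon on C4, Ca the alkene carbon on C1. Because C15 lies cis to C2 across C3=C4, the atoms C15, C4, C3, C2, C1 and C14 can be tied into a cyclohex-2-enone with C15 as its carbonyl. That ring fixes the enoate geometry and places C4 and C14 on either side of one carbonyl, so a C5–C13 chain on C4 reaches C14 through a 12-membered bridge.
2. Cuts, in retrosynthetic order: O–CH3; C14–S; C15–C14 (retro-Claisen of a bridged, non-enolisable β-keto sulfone); C13–C14 (macrocyclising enolate alkylation); C4–C5 together with C3=C4 (β-keto ester alkylation, then decarboxylative dehydrogenation); C1–Ca (conjugate addition to cyclohexenone); C11=C12 and C6–C7/C8–CH3 inside the chain.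
3. Forward: boronate 5 (steps 1–3) is added to cyclohexenone, which supplies the six-membered ring (step 4), and the ketone is acylated at C4 (step 5). Chain iodide 17 (steps 6–11) is attached at C4 and the enone is formed (steps 12–13). Sulfonylation, desilylation and bromination (steps 14–16) give bromide 23, the 12-membered bridge closes (step 17), and cutting C15–C14 releases the 14-membered ring (step 18) before desulfonylation and methylation (steps 19–20).
4. Stereochemistry: C1 from the (S)-BINAP–rhodium conjugate addition; Z at C3=C4 from the six-membered ring; E at C7=C8 from syn carboalumination; Z at C11=C12 from the Still–Gennari olefination.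

Key step: step 17

Remark 1: C4 in 8 and 18 and C14 in 21–25 are transient stereocentres that are erased later; these compounds are carried as epimer mixtures and their SMILES leave those centres open. C1 keeps one spatial arrangement throughout; its descriptor reads S in 7, 8, 18 and 19 and R in 21–27 only because the ranking of its neighbours changes.

Remark 2: enolates that a carbonate or hydride base forms and consumes in the same operation (steps 5, 12, 17) are not numbered; species prepared in a separate operation before the next reagent is added are numbered as intermediates.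

**Route**

Step 1
Reactants: 1 methyl hex-5-ynoate
Product: 2 2-methylhept-6-yn-2-ol
Conditions: MeMgBr (3.2 equiv), THF, 0 °C → rt
Reagents that add atoms: methylmagnesium bromide, C[Mg]Br
Why: Double Grignard addition to the ester gives the tertiary alcohol, and the excess of MeMgBr covers any reversible deprotonation of the terminal alkyne, which is recovered on work-up.

Step 2
Reactants: 2 2-methylhept-6-yn-2-ol
Product: 3 triethyl[(2-methylhept-6-yn-2-yl)oxy]silane
Conditions: Et3SiOTf, 2,6-lutidine, CH2Cl2, 0 °C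
Reagents that add atoms: triethylsilyl trifluoromethanesulfonate, CC[Si](CC)(CC)OS(=O)(=O)C(F)(F)F
Why: Silylation of a hindered tertiary alcohol with a silyl triflate and a non-nucleophilic base is standard and masks the hydroxyl against NaH, LiN(i-Pr)2 and PhSO2F in steps 5 and 14.

Step 3
Reactants: 3 triethyl[(2-methylhept-6-yn-2-yl)oxy]silane
Product: 5 alkenyl pinacol boronate 2-[6-methyl-6-(triethylsilyloxy)hept-1-en-2-yl]-4,4,5,5-tetramethyl-1,3,2-dioxaborolane, via alkenyldiisobutylalane 4 (not isolated)
Conditions: NiCl2(dppp) (3 mol %), i-Bu2AlH (1.3 equiv), THF, 0 → 22 °C; then MeOBpin, 0 → 80 °C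
Reagents that add atoms: 2-methoxy-4,4,5,5-tetramethyl-1,3,2-dioxaborolane, COB1OC(C)(C)C(C)(C)O1
Why: Nickel-catalysed hydroalumination of a terminal alkyl alkyne with the dppp ligand places aluminium on the internal carbon (Markovnikov sense), and the 1,1-disubstituted alkenylalane exchanges aluminium for boron with MeOBpin in the same flask, so that Ca carries boron.

Step 4
Reactants: 5 alkenyl pinacol boronate (1.5 equiv), 6 cyclohex-2-en-1-one
Product: 7 (3S)-3-[6-methyl-6-(triethylsilyloxy)hept-1-en-2-yl]cyclohexan-1-one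
Conditions: [RhCl(C2H4)2]2 (2.5 mol %), (S)-BINAP (5.5 mol %), aq. KOH (0.5 equiv), 1,4-dioxane/H2O 10:1, 60 °C
Reagents that add atoms: none
Why: Hayashi–Miyaura rhodium-catalysed asymmetric 1,4-addition, in which the alkenyl group passes from boron to the (S)-BINAP–rhodium hydroxide and is delivered to one face of the enone β-carbon, the face that with (S)-BINAP gives (S)-3-aryl- and (S)-3-alkenylcyclohexanones and here sets C1.

Step 5
Reactants: 7 (3S)-3-[6-methyl-6-(triethylsilyloxy)hept-1-en-2-yl]cyclohexan-1-one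
Product: 8 prop-2-en-1-yl (4S)-4-[6-methyl-6-(triethylsilyloxy)hept-1-en-2-yl]-2-oxocyclohexane-1-carboxylate (keto/enol mixture; ester on C4 of the target numbering)
Conditions: NaH (2.5 equiv), diallyl carbonate (2 equiv), THF, 65 °C
Reagents that add atoms: diallyl carbonate, C=CCOC(=O)OCC=C
Why: Claisen-type C-acylation under equilibrating conditions ends at the sodium enolate of the β-keto ester on the CH2 remote from C1, because the isomeric enolate at C14 would press the ester against the C1 substituent (allylic strain), the known preference of 3-substituted cyclohexanones; the ester-bearing carbon is epimerisable and later becomes sp2.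

Step 6
Reactants: 9 pent-4-yn-1-ol
Product: 10 pent-4-ynal
Conditions: TEMPO (10 mol %), PhI(OAc)2 (1.1 equiv), CH2Cl2, rt; solution used directly
Reagents that add atoms: none
Why: TEMPO-catalysed oxidation with PhI(OAc)2 as terminal oxidant stops at the aldehyde and leaves the alkyne alone, and the volatile aldehyde is taken on in solution.

Step 7
Reactants: 10 pent-4-ynal
Product: 11 ethyl (2Z)-2-methylhept-2-en-6-ynoate
Conditions: (CF3CH2O)2P(O)CH(CH3)CO2Et, KN(SiMe3)2, 18-crown-6, THF, −78 °C
Reagents that add atoms: ethyl 2-[bis(2,2,2-trifluoroethoxy)phosphoryl]propanoate, CCOC(=O)C(C)P(=O)(OCC(F)(F)F)OCC(F)(F)F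
Why: Still–Gennari olefination, in which the potassium anion of the electron-poor phosphonate adds to the aldehyde and the adduct collapses before it can equilibrate, which gives the Z trisubstituted enoate that becomes C11=C12.

Step 8
Reactants: 11 ethyl (2Z)-2-methylhept-2-en-6-ynoate
Product: 12 (2Z)-2-methylhept-2-en-6-yn-1-ol
Conditions: i-Bu2AlH (2.3 equiv), CH2Cl2, −78 → 0 °C
Reagents that add atoms: none
Why: 1,2-Reduction of the enoate with i-Bu2AlH at low temperature gives the allylic alcohol (C13–OH) without touching the alkyne or the Z double bond.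

Step 9
Reactants: 12 (2Z)-2-methylhept-2-en-6-yn-1-ol
Product: 13 tert-butyldimethyl{[(2Z)-2-methylhept-2-en-6-yn-1-yl]oxy}silane
Conditions: t-BuMe2SiCl, imidazole, DMF, rt
Reagents that add atoms: tert-butyldimethylsilyl chloride, CC(C)(C)[Si](C)(C)Cl
Why: Standard silylation of a primary alcohol gives an ether that survives Me3Al, zerovalent palladium and LiN(i-Pr)2 and is removed together with the triethylsilyl ether in step 15.

Step 10
Reactants: 13 tert-butyldimethyl{[(2Z)-2-methylhept-2-en-6-yn-1-yl]oxy}silane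
Product: 16 (3E,7Z)-9-(tert-butyldimethylsilyloxy)-4,8-dimethylnona-3,7-dien-1-ol, via alkenyldimethylalane 14 (not isolated), via lithium alkenylaluminate 15 (not isolated)
Conditions: Me3Al (2.5 equiv), Cp2ZrCl2 (0.25 equiv), CH2Cl2, 0 °C → rt; excess Me3Al removed in vacuo; n-BuLi (1 equiv), THF, −78 °C; oxirane (3 equiv), −78 → 0 °C
Reagents that add atoms: trimethylaluminium, C[Al](C)C; oxirane, C1CO1
Why: Negishi zirconium-catalysed carboalumination adds methyl and aluminium syn across the terminal alkyne with aluminium on the terminal carbon, which fixes the E geometry of C7=C8, and the derived lithium alkenylaluminate opens oxirane with retention at the alkenyl carbon to add C6 and C5 as a homoallylic alcohol.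

Step 11
Reactants: 16 (3E,7Z)-9-(tert-butyldimethylsilyloxy)-4,8-dimethylnona-3,7-dien-1-ol
Product: 17 tert-butyl{[(2Z,6E)-9-iodo-2,6-dimethylnona-2,6-dien-1-yl]oxy}dimethylsilane
Conditions: I2, PPh3, imidazole, CH2Cl2, 0 °C
Reagents that add atoms: iodine, II
Why: Appel-type iodination of the primary alcohol (SN2 at C5) with PPh3, I2 and imidazole leaves the allylic silyl ether and both alkenes intact.

Step 12
Reactants: 8 allyl β-keto ester, 17 chain iodide
Product: 18 prop-2-en-1-yl (4S)-1-[(3E,7Z)-9-(tert-butyldimethylsilyloxy)-4,8-dimethylnona-3,7-dien-1-yl]-4-[6-methyl-6-(triethylsilyloxy)hept-1-en-2-yl]-2-oxocyclohexane-1-carboxylate (epimers at the quaternary carbon)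
Conditions: Cs2CO3 (1.5 equiv), DMF, rt → 40 °C
Reagents that add atoms: none
Why: C-alkylation of the caesium enolate of a cyclic β-keto ester with a primary iodide (SN2) forms C4–C5 and a quaternary C4 whose configuration does not matter because C4 becomes sp2 in step 13.

Step 13
Reactants: 18 alkylated allyl β-keto ester
Product: 19 (5S)-2-[(3E,7Z)-9-(tert-butyldimethylsilyloxy)-4,8-dimethylnona-3,7-dien-1-yl]-5-[6-methyl-6-(triethylsilyloxy)hept-1-en-2-yl]cyclohex-2-en-1-one
Conditions: Pd(OAc)2 (10 mol %), dppe (10 mol %), MeCN, 80 °C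
Reagents that add atoms: none
Why: Tsuji decarboxylation–dehydrogenation of an allyl α-alkyl-β-keto carboxylate, in which zerovalent palladium ionises the allyl ester, CO2 is lost and the palladium enolate at C4 undergoes β-hydride elimination toward the ring CH2 (C3), the documented course for 2-alkylcyclohexanone substrates, so that the 2-substituted cyclohex-2-enone forms with C15 cis to C2 and propene is released.

Step 14
Reactants: 19 2,5-disubstituted cyclohex-2-enone
Product: 21 (5R)-2-[(3E,7Z)-9-(tert-butyldimethylsilyloxy)-4,8-dimethylnona-3,7-dien-1-yl]-5-[6-methyl-6-(triethylsilyloxy)hept-1-en-2-yl]-6-(phenylsulfonyl)cyclohex-2-en-1-one (C6 epimers), via lithium dienolate 20 (not isolated)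
Conditions: LiN(i-Pr)2 (2.1 equiv), THF, −78 °C; then PhSO2F (1.1 equiv), −78 → 0 °C
Reagents that add atoms: benzenesulfonyl fluoride, O=S(=O)(F)c1ccccc1
Why: Kinetic deprotonation of a 2-substituted cyclohex-2-enone by a lithium amide at −78 °C occurs at the α′ carbon (C14), as in carvone, and the cross-conjugated enolate is C-sulfonylated by the sulfonyl fluoride while the second equivalent of base holds the more acidic product as its enolate; the new centre C14 is uncontrolled and transient.

Step 15
Reactants: 21 bis-silylated β-keto sulfone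
Product: 22 (5R)-2-[(3E,7Z)-9-hydroxy-4,8-dimethylnona-3,7-dien-1-yl]-5-(6-hydroxy-6-methylhept-1-en-2-yl)-6-(phenylsulfonyl)cyclohex-2-en-1-one
Conditions: HF·pyridine, pyridine/THF, 0 °C → rt
Reagents that add atoms: none
Why: Fluoride-mediated cleavage of both silyl ethers under mildly acidic conditions, which the enone and the β-keto sulfone tolerate.

Step 16
Reactants: 22 diol
Product: 23 (5R)-2-[(3E,7Z)-9-bromo-4,8-dimethylnona-3,7-dien-1-yl]-5-(6-hydroxy-6-methylhept-1-en-2-yl)-6-(phenylsulfonyl)cyclohex-2-en-1-one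
Conditions: CBr4 (1.2 equiv), PPh3 (1.2 equiv), CH2Cl2, −20 → 0 °C
Reagents that add atoms: tetrabromomethane, BrC(Br)(Br)Br
Why: Appel bromination converts the primary allylic alcohol into the bromide by SN2 at C13 without allylic transposition or loss of the Z geometry, while the tertiary alcohol reacts far more slowly at low temperature.

Step 17
Reactants: 23 bromo β-keto sulfone
Product: 24 (4E,8Z,12R)-12-(6-hydroxy-6-methylhept-1-en-2-yl)-5,9-dimethyl-11-(phenylsulfonyl)bicyclo[9.3.1]pentadeca-1(14),4,8-trien-15-one (bridgeheads are C4 and C14 of the target numbering; C14 configuration not assigned)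
Conditions: Cs2CO3 (5 equiv), MeCN, 50 °C; 23 added by syringe pump over 12 h (final concentration 2 mM)
Reagents that add atoms: none
Why: Cs2CO3 removes the C14 proton, the most acidic one in 23 because it lies between the ketone and the sulfonyl group, and the enolate displaces the primary allylic bromide at C13 in an intramolecular SN2 C-alkylation, the reaction type established for β-keto sulfones and for carbonate-mediated macrocyclisation of stabilised carbanions onto allylic halides. The ring that closes is the 12-membered ring C14–C13–C12–C11–C10–C9–C8–C7–C6–C5–C4–C15 in a 12-exo-tet mode, which completes the 14-carbon perimeter C1–C14 as the large ring of a bicyclo[9.3.1] skeleton. The new stereocentre at C14 should form with the bridge on the face away from the C1 alkenyl group, but its configuration is immaterial because C14 ends as a methylene after steps 18 and 19. The step needs C- over O-alkylation, SN2 over SN2′ and ring closure over oligomerisation: the soft sulfonyl-stabilised enolate and the soft, unhindered primary allylic bromide favour attack through carbon at C13, the cyclohexenone holds C4 and C14 two bonds apart while the Z alkene at C11=C12 turns the chain back toward C14, and slow addition at high dilution suppresses intermolecular alkylation. The Z geometry at C11=C12 and the E geometry at C7=C8 are carried through unchanged because no allyl–metal intermediate is involved.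

Step 18
Reactants: 24 bridged keto sulfone
Product: 25 (1Z,4R,7Z,11E)-4-(6-hydroxy-6-methylhept-1-en-2-yl)-7,11-dimethyl-5-(phenylsulfonyl)cyclotetradeca-1,7,11-triene-1-carboxylic acid (C5 epimers; C5 is C14 of the target numbering)
Conditions: LiOH·H2O (5 equiv), THF/H2O 3:1, 0 °C → rt; then 1 M HCl to pH 3
Reagents that add atoms: lithium hydroxide, [Li+].[OH-]
Why: Retro-Claisen (acyl cleavage) of a non-enolisable β-keto sulfone, in which hydroxide adds to C15, the tetrahedral intermediate expels the sulfonyl-stabilised carbanion at C14 with release of the bridge strain, and the irreversibly formed carboxylate keeps C2 cis to C15 because the C3=C4 bond is not touched.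

Step 19
Reactants: 25 sulfonyl acid
Product: 26 (1Z,4R,7Z,11E)-4-(6-hydroxy-6-methylhept-1-en-2-yl)-7,11-dimethylcyclotetradeca-1,7,11-triene-1-carboxylic acid
Conditions: 6 % Na(Hg) (excess), Na2HPO4, MeOH/THF, −20 °C → rt; then aq. NaH2PO4
Reagents that add atoms: none
Why: Reductive desulfonylation with sodium amalgam, Na(Hg), in buffered methanol cleaves the C14–S bond by electron transfer and protonation, which turns C14 into a methylene, while the conjugated acid is shielded from reduction as its carboxylate and C1 is not affected.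

Step 20
Reactants: 26 macrocyclic enoic acid
Product: 27 methyl (1Z,4R,7Z,11E)-4-(6-hydroxy-6-methylhept-1-en-2-yl)-7,11-dimethylcyclotetradeca-1,7,11-triene-1-carboxylate (CNP0326472.1)
Conditions: MeI (3 equiv), K2CO3 (2 equiv), DMF, 0 °C → rt
Reagents that add atoms: iodomethane, CI
Why: SN2 O-alkylation of the potassium carboxylate with iodomethane gives the methyl ester without touching the tertiary alcohol or the alkene geometries.

**Compound list**

1 | methyl hex-5-ynoate | C#CCCCC(=O)OC | starting material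
2 | 2-methylhept-6-yn-2-ol | C#CCCCC(C)(C)O | intermediate
3 | triethyl[(2-methylhept-6-yn-2-yl)oxy]silane | C#CCCCC(C)(C)O[Si](CC)(CC)CC | intermediate
4 | diisobutyl[6-methyl-6-(triethylsilyloxy)hept-1-en-2-yl]alane | C=C([Al](CC(C)C)CC(C)C)CCCC(C)(C)O[Si](CC)(CC)CC | intermediate (not isolated)
5 | 2-[6-methyl-6-(triethylsilyloxy)hept-1-en-2-yl]-4,4,5,5-tetramethyl-1,3,2-dioxaborolane | C=C(B1OC(C)(C)C(C)(C)O1)CCCC(C)(C)O[Si](CC)(CC)CC | intermediate
6 | cyclohex-2-en-1-one | O=C1C=CCCC1 | starting material
7 | (3S)-3-[6-methyl-6-(triethylsilyloxy)hept-1-en-2-yl]cyclohexan-1-one | O=C1CCC[C@H](C(=C)CCCC(C)(C)O[Si](CC)(CC)CC)C1 | intermediate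
8 | prop-2-en-1-yl (4S)-4-[6-methyl-6-(triethylsilyloxy)hept-1-en-2-yl]-2-oxocyclohexane-1-carboxylate | O=C1C(C(=O)OCC=C)CC[C@H](C(=C)CCCC(C)(C)O[Si](CC)(CC)CC)C1 | intermediate
9 | pent-4-yn-1-ol | C#CCCCO | starting material
10 | pent-4-ynal | C#CCCC=O | intermediate
11 | ethyl (2Z)-2-methylhept-2-en-6-ynoate | C#CCC/C=C(/C)C(=O)OCC | intermediate
12 | (2Z)-2-methylhept-2-en-6-yn-1-ol | C#CCC/C=C(/C)CO | intermediate
13 | tert-butyldimethyl{[(2Z)-2-methylhept-2-en-6-yn-1-yl]oxy}silane | C#CCC/C=C(/C)CO[Si](C)(C)C(C)(C)C | intermediate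
14 | [(1E,5Z)-7-(tert-butyldimethylsilyloxy)-2,6-dimethylhepta-1,5-dien-1-yl]dimethylalane | C[Al](C)/C=C(\C)CC/C=C(/C)CO[Si](C)(C)C(C)(C)C | intermediate (not isolated)
15 | lithium butyl[(1E,5Z)-7-(tert-butyldimethylsilyloxy)-2,6-dimethylhepta-1,5-dien-1-yl]dimethylaluminate | [Li+].CCCC[Al-](C)(C)/C=C(\C)CC/C=C(/C)CO[Si](C)(C)C(C)(C)C | intermediate (not isolated)
16 | (3E,7Z)-9-(tert-butyldimethylsilyloxy)-4,8-dimethylnona-3,7-dien-1-ol | OCC/C=C(\C)CC/C=C(/C)CO[Si](C)(C)C(C)(C)C | intermediate
17 | tert-butyl{[(2Z,6E)-9-iodo-2,6-dimethylnona-2,6-dien-1-yl]oxy}dimethylsilane | ICC/C=C(\C)CC/C=C(/C)CO[Si](C)(C)C(C)(C)C | intermediate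
18 | prop-2-en-1-yl (4S)-1-[(3E,7Z)-9-(tert-butyldimethylsilyloxy)-4,8-dimethylnona-3,7-dien-1-yl]-4-[6-methyl-6-(triethylsilyloxy)hept-1-en-2-yl]-2-oxocyclohexane-1-carboxylate | O=C1C(C(=O)OCC=C)(CC/C=C(\C)CC/C=C(/C)CO[Si](C)(C)C(C)(C)C)CC[C@H](C(=C)CCCC(C)(C)O[Si](CC)(CC)CC)C1 | intermediate
19 | (5S)-2-[(3E,7Z)-9-(tert-butyldimethylsilyloxy)-4,8-dimethylnona-3,7-dien-1-yl]-5-[6-methyl-6-(triethylsilyloxy)hept-1-en-2-yl]cyclohex-2-en-1-one | O=C1C(CC/C=C(\C)CC/C=C(/C)CO[Si](C)(C)C(C)(C)C)=CC[C@H](C(=C)CCCC(C)(C)O[Si](CC)(CC)CC)C1 | intermediate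
20 | lithium cross-conjugated dienolate of 19 (C15–O, C15=C14) | [Li+].[O-]C1=C[C@@H](C(=C)CCCC(C)(C)O[Si](CC)(CC)CC)CC=C1CC/C=C(\C)CC/C=C(/C)CO[Si](C)(C)C(C)(C)C | intermediate (not isolated)
21 | (5R)-2-[(3E,7Z)-9-(tert-butyldimethylsilyloxy)-4,8-dimethylnona-3,7-dien-1-yl]-5-[6-methyl-6-(triethylsilyloxy)hept-1-en-2-yl]-6-(phenylsulfonyl)cyclohex-2-en-1-one | O=C1C(CC/C=C(\C)CC/C=C(/C)CO[Si](C)(C)C(C)(C)C)=CC[C@H](C(=C)CCCC(C)(C)O[Si](CC)(CC)CC)C1S(=O)(=O)c2ccccc2 | intermediate
22 | (5R)-2-[(3E,7Z)-9-hydroxy-4,8-dimethylnona-3,7-dien-1-yl]-5-(6-hydroxy-6-methylhept-1-en-2-yl)-6-(phenylsulfonyl)cyclohex-2-en-1-one | O=C1C(CC/C=C(\C)CC/C=C(/C)CO)=CC[C@H](C(=C)CCCC(C)(C)O)C1S(=O)(=O)c2ccccc2 | intermediate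
23 | (5R)-2-[(3E,7Z)-9-bromo-4,8-dimethylnona-3,7-dien-1-yl]-5-(6-hydroxy-6-methylhept-1-en-2-yl)-6-(phenylsulfonyl)cyclohex-2-en-1-one | O=C1C(CC/C=C(\C)CC/C=C(/C)CBr)=CC[C@H](C(=C)CCCC(C)(C)O)C1S(=O)(=O)c2ccccc2 | intermediate
24 | (4E,8Z,12R)-12-(6-hydroxy-6-methylhept-1-en-2-yl)-5,9-dimethyl-11-(phenylsulfonyl)bicyclo[9.3.1]pentadeca-1(14),4,8-trien-15-one | O=C1C2=CC[C@H](C(=C)CCCC(C)(C)O)C1(S(=O)(=O)c3ccccc3)C/C(C)=C\CC/C(C)=C/CC2 | intermediate
25 | (1Z,4R,7Z,11E)-4-(6-hydroxy-6-methylhept-1-en-2-yl)-7,11-dimethyl-5-(phenylsulfonyl)cyclotetradeca-1,7,11-triene-1-carboxylic acid | C=C(CCCC(C)(C)O)[C@H]1C/C=C(\C(=O)O)CC/C=C(\C)CC/C=C(/C)CC1S(=O)(=O)c2ccccc2 | intermediate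
26 | (1Z,4R,7Z,11E)-4-(6-hydroxy-6-methylhept-1-en-2-yl)-7,11-dimethylcyclotetradeca-1,7,11-triene-1-carboxylic acid | C=C(CCCC(C)(C)O)[C@H]1C/C=C(\C(=O)O)CC/C=C(\C)CC/C=C(/C)CC1 | intermediate
27 | methyl (1Z,4R,7Z,11E)-4-(6-hydroxy-6-methylhept-1-en-2-yl)-7,11-dimethylcyclotetradeca-1,7,11-triene-1-carboxylate | C=C(CCCC(C)(C)O)[C@H]1C/C=C(\C(=O)OC)CC/C=C(\C)CC/C=C(/C)CC1 | target

**Count**

Total steps: 20. Longest linear sequence: 15 steps (steps 6–11, then 12–20, from pent-4-yn-1-ol); the ring branch (steps 1–5, then 12–20) has 14.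

**Steps most likely to fail**

Step 17. The enolate may be alkylated on oxygen, which closes a ring of the same size, or by a second molecule, so that an enol ether or oligomers form in place of the carbon bridge. The fallback sets out from 16 and 8 and returns at 24: the two alkylations are run in the opposite order, so that C13–C14 is made between two molecules and the ring is closed at C4–C5. Desilylation of 16 with HF·pyridine gives (2Z,6E)-2,6-dimethylnona-2,6-diene-1,9-diol F1, and CBr4/PPh3 gives (2Z,6E)-1,9-dibromo-2,6-dimethylnona-2,6-diene F2. The dianion of 8 (NaH, then n-BuLi, THF, −78 °C) is alkylated at its γ-carbon C14 by the allylic end of F2 to give the C14-allylated β-keto ester bromide F3. Cs2CO3 with CsI in MeCN at high dilution then closes the 12-membered ring by C-alkylation of the β-keto ester at C4 to give the bridged allyl β-keto ester F4. Pd(OAc)2/dppe in MeCN at 80 °C converts it into the bridged enone F5. LiN(i-Pr)2 followed by PhSO2F sulfonylates the bridgehead C14 to give the triethylsilyl ether of the bridged keto sulfone F6, and HF·pyridine gives 24.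

Step 18. Conjugate addition of hydroxide at C3, or removal of a γ-hydrogen at C2 with migration of the C3=C4 double bond, may outrun addition to the hindered carbonyl, so that the position or geometry of the enoate is lost. The fallback sets out from 24 and returns at 25: the ketone is first taken out of conjugation by reduction and the ring is opened by a retro-aldol cleavage. Luche reduction (NaBH4, CeCl3·7H2O, MeOH, −40 °C) gives the bridged allylic alcohol F7. Its potassium alkoxide (KOt-Bu, t-BuOH/THF, 0 °C) fragments as a β-hydroxy sulfone with loss of the C14 sulfonyl carbanion to give the (Z)-enal sulfone F8, which is quenched cold to protect the enal geometry. Pinnick oxidation (NaClO2, NaH2PO4, 2-methylbut-2-ene, t-BuOH/H2O) gives 25.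

Step 14. The enolate may be sulfonylated on oxygen, or be quenched by proton transfer from the more acidic product, so that conversion stays incomplete. The fallback sets out from 19 and returns at 21: sulfur is introduced at the sulfide level and oxidised afterwards. LiN(i-Pr)2 in THF at −78 °C followed by S-phenyl benzenethiosulfonate gives the 6-(phenylthio)cyclohexenone F9, and (NH4)6Mo7O24·4H2O (catalytic) with H2O2 in EtOH at 0 °C oxidises sulfur selectively in the presence of the alkenes to give 21.

**Further compounds**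

F1 | step 17 | (2Z,6E)-2,6-dimethylnona-2,6-diene-1,9-diol | OCC/C=C(\C)CC/C=C(/C)CO
F2 | step 17 | (2Z,6E)-1,9-dibromo-2,6-dimethylnona-2,6-diene | BrCC/C=C(\C)CC/C=C(/C)CBr
F3 | step 17 | C14-allylated β-keto ester bromide, prop-2-en-1-yl 3-[(2Z,6E)-9-bromo-2,6-dimethylnona-2,6-dien-1-yl]-4-[6-methyl-6-(triethylsilyloxy)hept-1-en-2-yl]-2-oxocyclohexane-1-carboxylate | O=C1C(C(=O)OCC=C)CC[C@H](C(=C)CCCC(C)(C)O[Si](CC)(CC)CC)C1C/C(C)=C\CC/C(C)=C/CCBr
F4 | step 17 | bridged allyl β-keto ester (bicyclo[9.3.1]pentadeca-4,8-dien-15-one with the allyl ester on bridgehead C4 of the target numbering) | O=C1C2(C(=O)OCC=C)CC[C@H](C(=C)CCCC(C)(C)O[Si](CC)(CC)CC)C1C/C(C)=C\CC/C(C)=C/CC2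
F5 | step 17 | bridged enone, 12-[6-methyl-6-(triethylsilyloxy)hept-1-en-2-yl]-5,9-dimethylbicyclo[9.3.1]pentadeca-1(14),4,8-trien-15-one | O=C1C2=CC[C@H](C(=C)CCCC(C)(C)O[Si](CC)(CC)CC)C1C/C(C)=C\CC/C(C)=C/CC2
F6 | step 17 | triethylsilyl ether of the bridged keto sulfone 24 | O=C1C2=CC[C@H](C(=C)CCCC(C)(C)O[Si](CC)(CC)CC)C1(S(=O)(=O)c3ccccc3)C/C(C)=C\CC/C(C)=C/CC2
F7 | step 18 | bridged allylic alcohol, 12-(6-hydroxy-6-methylhept-1-en-2-yl)-5,9-dimethyl-11-(phenylsulfonyl)bicyclo[9.3.1]pentadeca-1(14),4,8-trien-15-ol | OC1C2=CC[C@H](C(=C)CCCC(C)(C)O)C1(S(=O)(=O)c3ccccc3)C/C(C)=C\CC/C(C)=C/CC2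
F8 | step 18 | (Z)-enal sulfone, (1Z,4R,7Z,11E)-4-(6-hydroxy-6-methylhept-1-en-2-yl)-7,11-dimethyl-5-(phenylsulfonyl)cyclotetradeca-1,7,11-triene-1-carbaldehyde | C=C(CCCC(C)(C)O)[C@H]1C/C=C(\C=O)CC/C=C(\C)CC/C=C(/C)CC1S(=O)(=O)c2ccccc2
F9 | step 14 | 6-(phenylthio)cyclohexenone, 2-[(3E,7Z)-9-(tert-butyldimethylsilyloxy)-4,8-dimethylnona-3,7-dien-1-yl]-5-[6-methyl-6-(triethylsilyloxy)hept-1-en-2-yl]-6-(phenylsulfanyl)cyclohex-2-en-1-one | O=C1C(CC/C=C(\C)CC/C=C(/C)CO[Si](C)(C)C(C)(C)C)=CC[C@H](C(=C)CCCC(C)(C)O[Si](CC)(CC)CC)C1Sc2ccccc2
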